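**Retrosynthetic overview**

1. Rings: A = piperidine, B = cycloheptene, C = cyclopentene, D = ester-bearing cyclopentane. The target comes from tetracycle 32 by Krapcho removal of an auxiliary second ester (the malonate is the activating group for the ester α-carbon), acid deprotection and N-methylation.
2. Key disconnection: the bond between the ring D methylene and the ester-bearing ring D carbon (5-exo-tet malonate alkylation). It is made in the same flask directly after the bond between the bromo-alkene carbon of ring C and the methylene-bearing carbon of ring A (7-exo carbopalladation with iodine transfer), so 32 comes from 30, which holds only rings A and C.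
3. Enabling feature: the ring D methylene sits on the quaternary carbon shared by rings A, B and D. That carbon has no hydrogen, and the methylene lies 1,5 to the ester α-carbon through the ring C alkene carbon. Carbopalladation of a 3-methylenepiperidine therefore gives a neopentyl palladium/iodide that cannot β-eliminate and is placed for five-ring closure.
4. 30 comes from B-alkyl Suzuki coupling of piperidine iodide 28 with bromo(iodo)cyclopentenyl malonate 11 (cyclopentane-1,3-dione, CBS reduction, SN2). 28 comes from 3-oxopiperidine 25, made by one-carbon ring expansion of a pyrrolidinone that is built by nickel-catalysed malonate/nitroalkene Michael addition, lactamisation and trans-alkylation with iodide 4.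
5. Order of ring formation: C (purchased five-membered ring), A (pyrrolidinone, then piperidine), then B and D together in the key step.

Key step: step 21

Remark: the sense of induction in steps 6 and 9 is assigned from the established models for these catalysts (both antipodes of each are purchasable), and 3-[(4-methoxybenzyl)oxy]propanal is taken as a purchasable aldehyde.

Abbreviations: TBS = tert-butyldimethylsilyl; PMB = 4-methoxybenzyl; Boc = tert-butoxycarbonyl; 9-BBN = 9-borabicyclo[3.3.1]nonane; QPhos = 1,2,3,4,5-pentaphenyl-1'-(di-tert-butylphosphino)ferrocene.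

**Route**

Step 1
Reactants: 1 methyl (3S)-3-hydroxypentanoate
Product: 2 methyl (3S)-3-[(tert-butyldimethylsilyl)oxy]pentanoate
Conditions: TBSCl, imidazole, DMF, rt
Reagents that add atoms: tert-butyldimethylsilyl chloride, C[Si](C)(Cl)C(C)(C)C
Why: Imidazole-promoted silyl ether formation at the secondary alcohol; the purchased (S)-carbinol centre, which becomes the side-chain carbinol of the target, is not touched.

Step 2
Reactants: 2 methyl (3S)-3-[(tert-butyldimethylsilyl)oxy]pentanoate
Product: 3 (3S)-3-[(tert-butyldimethylsilyl)oxy]pentan-1-ol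
Conditions: LiBH4, MeOH (1 equiv), THF, 0 °C → rt
Reagents that add atoms: none
Why: Hydride reduction of the ester to the primary alcohol; the silyl ether and the stereocentre are inert to LiBH4.

Step 3
Reactants: 3 (3S)-3-[(tert-butyldimethylsilyl)oxy]pentan-1-ol
Product: 4 tert-butyl{[(3S)-1-iodopentan-3-yl]oxy}dimethylsilane
Conditions: I2, PPh3, imidazole, CH2Cl2, 0 °C → rt
Reagents that add atoms: iodine, II
Why: Appel-type iodination of the primary alcohol through the alkoxyphosphonium iodide; no stereocentre is involved.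

Step 4
Reactants: 5 cyclopentane-1,3-dione
Product: 6 2-bromocyclopentane-1,3-dione (enol form)
Conditions: NBS, CH2Cl2, 0 °C → rt
Reagents that add atoms: N-bromosuccinimide, O=C1CCC(=O)N1Br
Why: Electrophilic α-halogenation of the enolised β-dicarbonyl at its only nucleophilic carbon.

Step 5
Reactants: 6 2-bromocyclopentane-1,3-dione (enol form)
Product: 7 2-bromo-3-iodocyclopent-2-en-1-one
Conditions: PPh3, I2, Et3N, MeCN, rt → 80 °C
Reagents that add atoms: iodine, II
Why: Conversion of the vinylogous acid into the β-iodo enone by the triphenylphosphine–iodine reagent (activation of the enol oxygen, addition–elimination by iodide); the dione is symmetrical, so only one product can form.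

Step 6
Reactants: 7 2-bromo-3-iodocyclopent-2-en-1-one
Product: 8 (1S)-2-bromo-3-iodocyclopent-2-en-1-ol
Conditions: (R)-2-methyl-CBS-oxazaborolidine (20 mol %), BH3·SMe2, THF, −20 °C
Reagents that add atoms: none
Why: Corey–Bakshi–Shibata reduction; the α-bromoalkenyl arm acts as the large group and the CH2 arm as the small one, so the (R)-catalyst should deliver hydride to the face that gives the (S)-carbinol.

Step 7
Reactants: 8 (1S)-2-bromo-3-iodocyclopent-2-en-1-ol; 9 dimethyl malonate
Product: 11 dimethyl 2-[(1S)-2-bromo-3-iodocyclopent-2-en-1-yl]propanedioate, via allylic mesylate 10 (not isolated)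
Conditions: MsCl, Et3N, CH2Cl2, −40 °C; then NaCH(CO2Me)2 (from 9 and NaH), THF, −40 → 0 °C
Reagents that add atoms: methanesulfonyl chloride, CS(Cl)(=O)=O (atoms retained only in 10)
Why: Mesylation and SN2 displacement by sodium dimethyl malonate with inversion (the SN2' path is blocked by the fully substituted iodo-bearing alkene carbon, and ionisation is disfavoured by the bromo substituent); this sets the ring C stereocentre with the malonate on the face later needed for ring D.

Step 8
Reactants: 12 3-[(4-methoxybenzyl)oxy]propanal; 13 nitromethane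
Product: 16 1-methoxy-4-({[(3E)-4-nitrobut-3-en-1-yl]oxy}methyl)benzene, via nitro alcohol 14 (not isolated), via nitro mesylate 15 (not isolated)
Conditions: MeNO2 (5 equiv), Et3N (0.2 equiv), THF, 0 °C → rt; then MsCl, Et3N, CH2Cl2, 0 °C
Reagents that add atoms: methanesulfonyl chloride, CS(Cl)(=O)=O (atoms retained only in 15)
Why: Henry reaction followed by mesylation and E1cB elimination; the conjugated nitroalkene should form as the more stable (E)-isomer.

Step 9
Reactants: 16 1-methoxy-4-({[(3E)-4-nitrobut-3-en-1-yl]oxy}methyl)benzene; 9 dimethyl malonate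
Product: 17 dimethyl 2-{(2R)-4-[(4-methoxybenzyl)oxy]-1-nitrobutan-2-yl}propanedioate
Conditions: NiBr2[(R,R)-N,N'-dibenzylcyclohexane-1,2-diamine]2 (2 mol %), toluene, rt
Reagents that add atoms: none
Why: Catalytic enantioselective Michael addition of a malonate to a nitroalkene; the chiral diamine–nickel enolate discriminates the nitroalkene faces and should set the ring A methine stereocentre as (R).

Step 10
Reactants: 17 dimethyl 2-{(2R)-4-[(4-methoxybenzyl)oxy]-1-nitrobutan-2-yl}propanedioate
Product: 19 methyl (3R,4R)-4-{2-[(4-methoxybenzyl)oxy]ethyl}-2-oxopyrrolidine-3-carboxylate, via amino diester 18 (not isolated)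
Conditions: H2 (4 bar), Raney Ni, MeOH, rt; then 50 °C
Reagents that add atoms: none
Why: Hydrogenation of the nitro group and spontaneous 5-exo-trig lactamisation of the amine onto one of the two equivalent esters; the remaining ester should settle trans to the ring substituent by enolisation (this centre is rebuilt in step 11).

Step 11
Reactants: 19 methyl (3R,4R)-4-{2-[(4-methoxybenzyl)oxy]ethyl}-2-oxopyrrolidine-3-carboxylate; 4 tert-butyl{[(3S)-1-iodopentan-3-yl]oxy}dimethylsilane
Product: 20 methyl (3S,4R)-3-{(3S)-3-[(tert-butyldimethylsilyl)oxy]pentyl}-4-{2-[(4-methoxybenzyl)oxy]ethyl}-2-oxopyrrolidine-3-carboxylate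
Conditions: NaH (1.0 equiv), DMF, 0 °C; then 4, 0 °C → rt
Reagents that add atoms: none
Why: C-alkylation of the β-amido ester enolate (malonate-type alkylation); the iodide should approach anti to the neighbouring ring substituent, so the pentyl chain ends trans and the ester cis to it, which sets the quaternary ring A stereocentre.

Step 12
Reactants: 20 methyl (3S,4R)-3-{(3S)-3-[(tert-butyldimethylsilyl)oxy]pentyl}-4-{2-[(4-methoxybenzyl)oxy]ethyl}-2-oxopyrrolidine-3-carboxylate
Product: 21 (3R,4R)-3-{(3S)-3-[(tert-butyldimethylsilyl)oxy]pentyl}-3-(hydroxymethyl)-4-{2-[(4-methoxybenzyl)oxy]ethyl}pyrrolidin-2-one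
Conditions: LiBH4, MeOH (2 equiv), THF, 0 → 40 °C
Reagents that add atoms: none
Why: Chemoselective hydride reduction of the ester (the future hydroxymethyl group) in the presence of the secondary lactam, which LiBH4 does not reduce.

Step 13
Reactants: 21 (3R,4R)-3-{(3S)-3-[(tert-butyldimethylsilyl)oxy]pentyl}-3-(hydroxymethyl)-4-{2-[(4-methoxybenzyl)oxy]ethyl}pyrrolidin-2-one
Product: 22 (3R,4R)-3-{[(tert-butyldimethylsilyl)oxy]methyl}-3-{(3S)-3-[(tert-butyldimethylsilyl)oxy]pentyl}-4-{2-[(4-methoxybenzyl)oxy]ethyl}pyrrolidin-2-one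
Conditions: TBSCl, imidazole, DMF, 40 °C
Reagents that add atoms: tert-butyldimethylsilyl chloride, C[Si](C)(Cl)C(C)(C)C
Why: Silyl ether formation at the neopentyl primary alcohol, which also removes the risk of retro-aldol loss of formaldehyde in the basic steps that follow.

Step 14
Reactants: 22 (3R,4R)-3-{[(tert-butyldimethylsilyl)oxy]methyl}-3-{(3S)-3-[(tert-butyldimethylsilyl)oxy]pentyl}-4-{2-[(4-methoxybenzyl)oxy]ethyl}pyrrolidin-2-one
Product: 23 tert-butyl (3R,4R)-3-{[(tert-butyldimethylsilyl)oxy]methyl}-3-{(3S)-3-[(tert-butyldimethylsilyl)oxy]pentyl}-4-{2-[(4-methoxybenzyl)oxy]ethyl}-2-oxopyrrolidine-1-carboxylate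
Conditions: Boc2O, DMAP (cat.), Et3N, MeCN, rt
Reagents that add atoms: di-tert-butyl dicarbonate, CC(C)(C)OC(=O)OC(=O)OC(C)(C)C
Why: DMAP-catalysed N-acylation of the lactam; the imide-type carbonyl so formed is activated for ring opening in step 15.

Step 15
Reactants: 23 tert-butyl (3R,4R)-3-{[(tert-butyldimethylsilyl)oxy]methyl}-3-{(3S)-3-[(tert-butyldimethylsilyl)oxy]pentyl}-4-{2-[(4-methoxybenzyl)oxy]ethyl}-2-oxopyrrolidine-1-carboxylate
Product: 24 tert-butyl N-[(2R,3R)-3-{[(tert-butyldimethylsilyl)oxy]methyl}-3-{(3S)-3-[(tert-butyldimethylsilyl)oxy]pentyl}-5-[dimethyl(oxo)-λ6-sulfanylidene]-2-{2-[(4-methoxybenzyl)oxy]ethyl}-4-oxopentyl]carbamate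
Conditions: Me3S(O)I, KOtBu, THF, reflux; then 23, 0 °C → rt
Reagents that add atoms: trimethylsulfoxonium iodide, [I-].C[S+](C)(C)=O
Why: Acylation of dimethylsulfoxonium methylide by the Boc-activated lactam (ring opening to a stabilised β-keto sulfoxonium ylide); the lactam carbonyl is the only electrophile of that reactivity and no stereocentre is affected.

Step 16
Reactants: 24 tert-butyl N-[(2R,3R)-3-{[(tert-butyldimethylsilyl)oxy]methyl}-3-{(3S)-3-[(tert-butyldimethylsilyl)oxy]pentyl}-5-[dimethyl(oxo)-λ6-sulfanylidene]-2-{2-[(4-methoxybenzyl)oxy]ethyl}-4-oxopentyl]carbamate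
Product: 25 tert-butyl (4R,5R)-4-{[(tert-butyldimethylsilyl)oxy]methyl}-4-{(3S)-3-[(tert-butyldimethylsilyl)oxy]pentyl}-5-{2-[(4-methoxybenzyl)oxy]ethyl}-3-oxopiperidine-1-carboxylate
Conditions: [Ir(cod)Cl]2 (1.5 mol %), ClCH2CH2Cl, 80 °C
Reagents that add atoms: none
Why: Iridium-carbene formation from the sulfoxonium ylide and intramolecular N–H insertion of the carbamate closes the six-membered ring A (overall a one-carbon ring expansion of the lactam).

Step 17
Reactants: 25 tert-butyl (4R,5R)-4-{[(tert-butyldimethylsilyl)oxy]methyl}-4-{(3S)-3-[(tert-butyldimethylsilyl)oxy]pentyl}-5-{2-[(4-methoxybenzyl)oxy]ethyl}-3-oxopiperidine-1-carboxylate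
Product: 26 tert-butyl (4S,5R)-4-{[(tert-butyldimethylsilyl)oxy]methyl}-4-{(3S)-3-[(tert-butyldimethylsilyl)oxy]pentyl}-5-{2-[(4-methoxybenzyl)oxy]ethyl}-3-methylidenepiperidine-1-carboxylate
Conditions: Ph3PCH3Br, KOtBu, THF, 0 → 60 °C
Reagents that add atoms: methyltriphenylphosphonium bromide, [Br-].C[P+](c1ccccc1)(c1ccccc1)c1ccccc1
Why: Wittig methylenation of the ketone installs the exocyclic alkene whose CH2 becomes the ring D methylene; the descriptor change at the quaternary carbon is only a priority change.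

Step 18
Reactants: 26 tert-butyl (4S,5R)-4-{[(tert-butyldimethylsilyl)oxy]methyl}-4-{(3S)-3-[(tert-butyldimethylsilyl)oxy]pentyl}-5-{2-[(4-methoxybenzyl)oxy]ethyl}-3-methylidenepiperidine-1-carboxylate
Product: 27 tert-butyl (4S,5R)-4-{[(tert-butyldimethylsilyl)oxy]methyl}-4-{(3S)-3-[(tert-butyldimethylsilyl)oxy]pentyl}-5-(2-hydroxyethyl)-3-methylidenepiperidine-1-carboxylate
Conditions: DDQ, CH2Cl2/pH 7 buffer (10:1), 0 °C → rt
Reagents that add atoms: none
Why: Oxidative cleavage of the PMB ether by DDQ; the silyl ethers, the carbamate and the 1,1-disubstituted alkene should not react.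

Step 19
Reactants: 27 tert-butyl (4S,5R)-4-{[(tert-butyldimethylsilyl)oxy]methyl}-4-{(3S)-3-[(tert-butyldimethylsilyl)oxy]pentyl}-5-(2-hydroxyethyl)-3-methylidenepiperidine-1-carboxylate
Product: 28 tert-butyl (4S,5R)-4-{[(tert-butyldimethylsilyl)oxy]methyl}-4-{(3S)-3-[(tert-butyldimethylsilyl)oxy]pentyl}-5-(2-iodoethyl)-3-methylidenepiperidine-1-carboxylate
Conditions: I2, PPh3, imidazole, CH2Cl2, 0 °C → rt
Reagents that add atoms: iodine, II
Why: Appel-type iodination of the primary alcohol; the nitrogen is kept as a carbamate so that it cannot cyclise onto the 2-iodoethyl group.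

Step 20
Reactants: 28 tert-butyl (4S,5R)-4-{[(tert-butyldimethylsilyl)oxy]methyl}-4-{(3S)-3-[(tert-butyldimethylsilyl)oxy]pentyl}-5-(2-iodoethyl)-3-methylidenepiperidine-1-carboxylate; 11 dimethyl 2-[(1S)-2-bromo-3-iodocyclopent-2-en-1-yl]propanedioate
Product: 30 tert-butyl (4S,5R)-5-{2-[(3S)-2-bromo-3-(1,3-dimethoxy-1,3-dioxopropan-2-yl)cyclopent-1-en-1-yl]ethyl}-4-{[(tert-butyldimethylsilyl)oxy]methyl}-4-{(3S)-3-[(tert-butyldimethylsilyl)oxy]pentyl}-3-methylidenepiperidine-1-carboxylate, via lithium alkylborate 29 (not isolated)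
Conditions: 9-MeO-9-BBN, t-BuLi (2.1 equiv), Et2O/THF, −78 °C → rt; then 11, PdCl2(dppf) (5 mol %), AsPh3, aq. K3PO4, DMF, rt
Reagents that add atoms: 9-methoxy-9-borabicyclo[3.3.1]nonane, COB1C2CCCC1CCC2 (atoms retained only in 29)
Why: B-alkyl Suzuki–Miyaura coupling through the borate made by iodine–lithium exchange and trapping with B-methoxy-9-BBN; oxidative addition should be selective for the alkenyl C–I bond over the neighbouring C–Br bond, and no stereocentre is touched.

Step 21
Reactants: 30 tert-butyl (4S,5R)-5-{2-[(3S)-2-bromo-3-(1,3-dimethoxy-1,3-dioxopropan-2-yl)cyclopent-1-en-1-yl]ethyl}-4-{[(tert-butyldimethylsilyl)oxy]methyl}-4-{(3S)-3-[(tert-butyldimethylsilyl)oxy]pentyl}-3-methylidenepiperidine-1-carboxylate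
Product: 32 tetracyclic geminal diester (rings A to D closed; N-Boc; both silyl ethers retained), via neopentyl iodide 31 (not isolated)
Conditions: Pd(QPhos)2 (7.5 mol %), KI (2 equiv), toluene (0.02 M), 100 °C; then Cs2CO3, DMF, 60 °C, same flask
Reagents that add atoms: potassium iodide, [K+].[I-] (iodine retained only in 31)
Why: Zerovalent palladium inserts into the alkenyl C–Br bond of ring C, the alkenylpalladium adds across the 3-methylene group of ring A in the 7-exo-trig mode (ring B), and the neopentyl palladium so formed, which has no β-hydrogen, undergoes bromide-to-iodide exchange and C(sp3)–I reductive elimination to 31; Cs2CO3 then generates the malonate anion, which displaces the iodide in a 5-exo-tet alkylation that joins the ring D methylene to the ester-bearing carbon (ring D). The closest known reaction types are the palladium-catalysed alkene carboiodination with halide exchange (a Heck-type cyclisation ended by halogen transfer) and the intramolecular alkylation of a malonate. Ring B therefore closes by syn-carbopalladation and ring D by SN2. The new quaternary stereocentre is controlled by the ring A methine that carries the two-carbon tether, because a seven-membered ring can span the 1,3-positions of ring A only on the face of that tether; the malonate carbon is not stereogenic, and the existing ring C stereocentre holds the malonate on the face of the iodomethyl group. The step needs exo over endo insertion (secured by the 1,1-disubstituted alkene and the ring size), no β-hydride elimination (secured by the hydrogen-free quaternary carbon) and C- over O-alkylation (secured by five-ring closure onto a soft iodide).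

Step 22
Reactants: 32 tetracyclic geminal diester (rings A to D closed; N-Boc; both silyl ethers retained)
Product: 33 tetracyclic mono ester (ester on the concave face as in the target; N-Boc; both silyl ethers retained)
Conditions: LiCl (3 equiv), H2O (2 equiv), DMSO, 140 °C
Reagents that add atoms: none
Why: Krapcho dealkoxycarbonylation (chloride SN2 at an ester methyl, then decarboxylation); the ester enolate should be protonated on the convex face of the bicyclo[3.3.0]octene, anti to ring C and to the quaternary carbon shared by rings A and B, which leaves the ester cis to both as in the target.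

Step 23
Reactants: 33 tetracyclic mono ester (ester on the concave face as in the target; N-Boc; both silyl ethers retained)
Product: 34 N-demethyl target (secondary amine with free hydroxymethyl and side-chain hydroxyl)
Conditions: HCl (3 M in MeOH), 0 °C → rt; NaHCO3 work-up
Reagents that add atoms: none
Why: Acid methanolysis removes both TBS ethers and the Boc group in one operation; in methanol the hydroxy ester is favoured over a bridged lactone and the stereocentres are not enolised under acid.

Step 24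
Reactants: 34 N-demethyl target (secondary amine with free hydroxymethyl and side-chain hydroxyl)
Product: 35 CNP0291564.1
Conditions: CH2O (37 % aq.), NaBH(OAc)3, AcOH (cat.), ClCH2CH2Cl, rt
Reagents that add atoms: formaldehyde, C=O
Why: Reductive amination of the secondary amine with formaldehyde (N-methylation); NaBH(OAc)3 leaves the methyl ester and the tetrasubstituted alkene untouched.

**Compound list**

1 | methyl (3S)-3-hydroxypentanoate | CC[C@H](O)CC(=O)OC | starting material
2 | methyl (3S)-3-[(tert-butyldimethylsilyl)oxy]pentanoate | CC[C@H](O[Si](C)(C)C(C)(C)C)CC(=O)OC | intermediate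
3 | (3S)-3-[(tert-butyldimethylsilyl)oxy]pentan-1-ol | CC[C@H](O[Si](C)(C)C(C)(C)C)CCO | intermediate
4 | tert-butyl{[(3S)-1-iodopentan-3-yl]oxy}dimethylsilane | CC[C@H](O[Si](C)(C)C(C)(C)C)CCI | intermediate
5 | cyclopentane-1,3-dione | O=C1CCC(=O)C1 | starting material
6 | 2-bromocyclopentane-1,3-dione, drawn as its enol 2-bromo-3-hydroxycyclopent-2-en-1-one | OC1=C(Br)C(=O)CC1 | intermediate
7 | 2-bromo-3-iodocyclopent-2-en-1-one | O=C1CCC(I)=C1Br | intermediate
8 | (1S)-2-bromo-3-iodocyclopent-2-en-1-ol | BrC1=C(I)CC[C@@H]1O | intermediate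
9 | dimethyl malonate | COC(=O)CC(=O)OC | starting material
10 | (1S)-2-bromo-3-iodocyclopent-2-en-1-yl methanesulfonate | BrC1=C(I)CC[C@@H]1OS(C)(=O)=O | intermediate
11 | dimethyl 2-[(1S)-2-bromo-3-iodocyclopent-2-en-1-yl]propanedioate | BrC1=C(I)CC[C@H]1C(C(=O)OC)C(=O)OC | intermediate
12 | 3-[(4-methoxybenzyl)oxy]propanal | COc1ccc(COCCC=O)cc1 | starting material
13 | nitromethane | C[N+](=O)[O-] | starting material
14 | 4-[(4-methoxybenzyl)oxy]-1-nitrobutan-2-ol (racemic) | COc1ccc(COCCC(O)C[N+](=O)[O-])cc1 | intermediate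
15 | 4-[(4-methoxybenzyl)oxy]-1-nitrobutan-2-yl methanesulfonate (racemic) | COc1ccc(COCCC(OS(C)(=O)=O)C[N+](=O)[O-])cc1 | intermediate
16 | 1-methoxy-4-({[(3E)-4-nitrobut-3-en-1-yl]oxy}methyl)benzene | COc1ccc(COCC/C=C/[N+](=O)[O-])cc1 | intermediate
17 | dimethyl 2-{(2R)-4-[(4-methoxybenzyl)oxy]-1-nitrobutan-2-yl}propanedioate | COC(=O)C(C(=O)OC)[C@H](C[N+](=O)[O-])CCOCc1ccc(OC)cc1 | intermediate
18 | dimethyl 2-{(2R)-1-amino-4-[(4-methoxybenzyl)oxy]butan-2-yl}propanedioate | COC(=O)C(C(=O)OC)[C@H](CN)CCOCc1ccc(OC)cc1 | intermediate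
19 | methyl (3R,4R)-4-{2-[(4-methoxybenzyl)oxy]ethyl}-2-oxopyrrolidine-3-carboxylate (trans) | COC(=O)[C@H]1C(=O)NC[C@@H]1CCOCc1ccc(OC)cc1 | intermediate
20 | methyl (3S,4R)-3-{(3S)-3-[(tert-butyldimethylsilyl)oxy]pentyl}-4-{2-[(4-methoxybenzyl)oxy]ethyl}-2-oxopyrrolidine-3-carboxylate | COC(=O)[C@]1(CC[C@@H](O[Si](C)(C)C(C)(C)C)CC)C(=O)NC[C@@H]1CCOCc1ccc(OC)cc1 | intermediate
21 | (3R,4R)-3-{(3S)-3-[(tert-butyldimethylsilyl)oxy]pentyl}-3-(hydroxymethyl)-4-{2-[(4-methoxybenzyl)oxy]ethyl}pyrrolidin-2-one | OC[C@]1(CC[C@@H](O[Si](C)(C)C(C)(C)C)CC)C(=O)NC[C@@H]1CCOCc1ccc(OC)cc1 | intermediate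
22 | (3R,4R)-3-{[(tert-butyldimethylsilyl)oxy]methyl}-3-{(3S)-3-[(tert-butyldimethylsilyl)oxy]pentyl}-4-{2-[(4-methoxybenzyl)oxy]ethyl}pyrrolidin-2-one | CC(C)(C)[Si](C)(C)OC[C@]1(CC[C@@H](O[Si](C)(C)C(C)(C)C)CC)C(=O)NC[C@@H]1CCOCc1ccc(OC)cc1 | intermediate
23 | tert-butyl (3R,4R)-3-{[(tert-butyldimethylsilyl)oxy]methyl}-3-{(3S)-3-[(tert-butyldimethylsilyl)oxy]pentyl}-4-{2-[(4-methoxybenzyl)oxy]ethyl}-2-oxopyrrolidine-1-carboxylate | CC(C)(C)[Si](C)(C)OC[C@]1(CC[C@@H](O[Si](C)(C)C(C)(C)C)CC)C(=O)N(C(=O)OC(C)(C)C)C[C@@H]1CCOCc1ccc(OC)cc1 | intermediate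
24 | tert-butyl N-[(2R,3R)-3-{[(tert-butyldimethylsilyl)oxy]methyl}-3-{(3S)-3-[(tert-butyldimethylsilyl)oxy]pentyl}-5-[dimethyl(oxo)-λ6-sulfanylidene]-2-{2-[(4-methoxybenzyl)oxy]ethyl}-4-oxopentyl]carbamate (β-keto sulfoxonium ylide) | CC(C)(C)[Si](C)(C)OC[C@](CC[C@@H](O[Si](C)(C)C(C)(C)C)CC)(C(=O)C=S(C)(C)=O)[C@H](CNC(=O)OC(C)(C)C)CCOCc1ccc(OC)cc1 | intermediate
25 | tert-butyl (4R,5R)-4-{[(tert-butyldimethylsilyl)oxy]methyl}-4-{(3S)-3-[(tert-butyldimethylsilyl)oxy]pentyl}-5-{2-[(4-methoxybenzyl)oxy]ethyl}-3-oxopiperidine-1-carboxylate | CC(C)(C)OC(=O)N1CC(=O)[C@](CO[Si](C)(C)C(C)(C)C)(CC[C@@H](O[Si](C)(C)C(C)(C)C)CC)[C@@H](CCOCc2ccc(OC)cc2)C1 | intermediate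
26 | tert-butyl (4S,5R)-4-{[(tert-butyldimethylsilyl)oxy]methyl}-4-{(3S)-3-[(tert-butyldimethylsilyl)oxy]pentyl}-5-{2-[(4-methoxybenzyl)oxy]ethyl}-3-methylidenepiperidine-1-carboxylate | CC(C)(C)OC(=O)N1CC(=C)[C@](CO[Si](C)(C)C(C)(C)C)(CC[C@@H](O[Si](C)(C)C(C)(C)C)CC)[C@@H](CCOCc2ccc(OC)cc2)C1 | intermediate
27 | tert-butyl (4S,5R)-4-{[(tert-butyldimethylsilyl)oxy]methyl}-4-{(3S)-3-[(tert-butyldimethylsilyl)oxy]pentyl}-5-(2-hydroxyethyl)-3-methylidenepiperidine-1-carboxylate | CC(C)(C)OC(=O)N1CC(=C)[C@](CO[Si](C)(C)C(C)(C)C)(CC[C@@H](O[Si](C)(C)C(C)(C)C)CC)[C@@H](CCO)C1 | intermediate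
28 | tert-butyl (4S,5R)-4-{[(tert-butyldimethylsilyl)oxy]methyl}-4-{(3S)-3-[(tert-butyldimethylsilyl)oxy]pentyl}-5-(2-iodoethyl)-3-methylidenepiperidine-1-carboxylate | CC(C)(C)OC(=O)N1CC(=C)[C@](CO[Si](C)(C)C(C)(C)C)(CC[C@@H](O[Si](C)(C)C(C)(C)C)CC)[C@@H](CCI)C1 | intermediate
29 | lithium B-methoxy-B-alkyl-9-borabicyclo[3.3.1]nonane borate of 28 (boron in place of iodine) | CC(C)(C)OC(=O)N1CC(=C)[C@](CO[Si](C)(C)C(C)(C)C)(CC[C@@H](O[Si](C)(C)C(C)(C)C)CC)[C@@H](CC[B-]2(OC)C3CCCC2CCC3)C1.[Li+] | intermediate
30 | tert-butyl (4S,5R)-5-{2-[(3S)-2-bromo-3-(1,3-dimethoxy-1,3-dioxopropan-2-yl)cyclopent-1-en-1-yl]ethyl}-4-{[(tert-butyldimethylsilyl)oxy]methyl}-4-{(3S)-3-[(tert-butyldimethylsilyl)oxy]pentyl}-3-methylidenepiperidine-1-carboxylate | CC(C)(C)OC(=O)N1CC(=C)[C@](CO[Si](C)(C)C(C)(C)C)(CC[C@@H](O[Si](C)(C)C(C)(C)C)CC)[C@@H](CCC2=C(Br)[C@H](C(C(=O)OC)C(=O)OC)CC2)C1 | intermediate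
31 | tricyclic neopentyl iodide: rings A, B and C closed, iodomethyl on the new quaternary carbon, malonate on ring C, N-Boc, two TBS ethers, ring stereocentres as in the target | CC[C@H](O[Si](C)(C)C(C)(C)C)CC[C@]1(CO[Si](C)(C)C(C)(C)C)[C@H]2CCC3=C([C@@H](CC3)C(C(=O)OC)C(=O)OC)[C@]1(CI)CN(C(=O)OC(C)(C)C)C2 | intermediate
32 | tetracyclic geminal diester: rings A to D closed, two methyl esters on the ring D carbon next to the methylene, N-Boc, two TBS ethers, ring stereocentres as in the target | CC[C@H](O[Si](C)(C)C(C)(C)C)CC[C@]1(CO[Si](C)(C)C(C)(C)C)[C@H]2CCC3=C4[C@@H](CC3)C(C(=O)OC)(C(=O)OC)C[C@]41CN(C(=O)OC(C)(C)C)C2 | intermediate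
33 | tetracyclic mono ester: as 32 with one methyl ester, configured as in the target | CC[C@H](O[Si](C)(C)C(C)(C)C)CC[C@]1(CO[Si](C)(C)C(C)(C)C)[C@H]2CCC3=C4[C@@H](CC3)[C@@H](C(=O)OC)C[C@]41CN(C(=O)OC(C)(C)C)C2 | intermediate
34 | N-demethyl target: secondary amine, free hydroxymethyl and (S)-3-hydroxypentyl groups, methyl ester | CC[C@H](O)CC[C@]1(CO)[C@H]2CCC3=C4[C@@H](CC3)[C@@H](C(=O)OC)C[C@]41CNC2 | intermediate
35 | CNP0291564.1 | CC[C@H](O)CC[C@]1(CO)[C@H]2CCC3=C4[C@@H](CC3)[C@@H](C(=O)OC)C[C@]41CN(C)C2 | target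

**Step count and risks**

Total step count: 24 (steps 1–3 make iodide 4, steps 4–7 make cyclopentene 11, steps 8–24 are the main line).
Longest linear sequence: 17 steps (12 → 35, steps 8–24).

Steps most likely to fail:

1. Step 21. The carbopalladation must take place at a 1,1-disubstituted alkene that sits next to a quaternary carbon. The carbon–iodine reductive elimination may lose to proto-depalladation or to 3-exo attack of the neopentyl palladium on the ring C alkene, and the neopentyl displacement may be slow. Fallback: it sets out from 30 and replaces halogen transfer by boron capture. A Heck cyclisation ended by borylation (Pd(OAc)2, PPh3, B2pin2, KOAc, DMF, 80 °C) should give the neopentyl pinacol boronate F1. Oxidation with NaBO3·4H2O in THF/H2O gives the neopentyl alcohol F2. Tf2O and 2,6-lutidine at −78 °C give the neopentyl triflate F3, which is treated in the same flask with Cs2CO3 so that the malonate closes ring D on the far better leaving group. The fallback comes back to the route at 32.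

2. Step 15. Addition of the sulfoxonium ylide to the lactam carbonyl may be slow because that carbonyl flanks a quaternary carbon, and attack at the Boc carbonyl would strip the activating group. Fallback: it sets out from 23 and builds ring A by N-allylation instead of N–H insertion. MeMgBr (THF, −78 °C) opens the Boc-activated lactam to the methyl ketone F4. Wittig methylenation (Ph3PCH3Br, KOtBu) gives the isopropenyl compound F5. Ene-type allylic chlorination (NCS, PhSeCl cat., CH2Cl2) gives the 2-(chloromethyl)allyl compound F6, in which the two allylic carbons of the isopropenyl group are equivalent, so no regiochemical issue arises. NaH in DMF then closes the piperidine by 6-exo-tet N-alkylation of the carbamate. The fallback comes back to the route at 26 and leaves out 24 and 25.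

3. Step 22. Facial control in the protonation of the ester enolate may be poor, or the ester may epimerise at 140 °C, giving a mixture at the ester-bearing ring D carbon. Fallback: it sets out from 33 obtained together with its ring D epimer F7 and uses the cis-1,3 relation of the ester and the hydroxymethyl-bearing carbon. HF·pyridine (THF, pyridine) removes both silyl ethers and keeps the Boc group, giving the diol F8 from 33 and the epimeric diol F9 from F7. KOtBu (0.3 equiv) in toluene at 80 °C with removal of methanol epimerises the ester α-carbon; only the epimer with the carboxyl cis to the hydroxymethyl carbon can close the bridged seven-membered lactone F10, which drains the mixture. The conditions of step 23 (HCl in MeOH) then open the lactone by acid methanolysis without epimerisation and remove the Boc group. The fallback comes back to the route at 34.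

**Further compounds**

F1 | step 21 | tricyclic neopentyl pinacol boronate (as 31 with Bpin in place of iodine) | CC[C@H](O[Si](C)(C)C(C)(C)C)CC[C@]1(CO[Si](C)(C)C(C)(C)C)[C@H]2CCC3=C([C@@H](CC3)C(C(=O)OC)C(=O)OC)[C@]1(CB4OC(C)(C)C(C)(C)O4)CN(C(=O)OC(C)(C)C)C2
F2 | step 21 | tricyclic neopentyl alcohol (as 31 with OH in place of iodine) | CC[C@H](O[Si](C)(C)C(C)(C)C)CC[C@]1(CO[Si](C)(C)C(C)(C)C)[C@H]2CCC3=C([C@@H](CC3)C(C(=O)OC)C(=O)OC)[C@]1(CO)CN(C(=O)OC(C)(C)C)C2
F3 | step 21 | tricyclic neopentyl trifluoromethanesulfonate (as 31 with OTf in place of iodine) | CC[C@H](O[Si](C)(C)C(C)(C)C)CC[C@]1(CO[Si](C)(C)C(C)(C)C)[C@H]2CCC3=C([C@@H](CC3)C(C(=O)OC)C(=O)OC)[C@]1(COS(=O)(=O)C(F)(F)F)CN(C(=O)OC(C)(C)C)C2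
F4 | step 15 | ring-opened methyl ketone (as 24 with acetyl in place of the keto ylide) | CC(C)(C)[Si](C)(C)OC[C@](CC[C@@H](O[Si](C)(C)C(C)(C)C)CC)(C(C)=O)[C@H](CNC(=O)OC(C)(C)C)CCOCc1ccc(OC)cc1
F5 | step 15 | isopropenyl compound (as F4 with C(CH3)=CH2 in place of acetyl) | CC(C)(C)[Si](C)(C)OC[C@](CC[C@@H](O[Si](C)(C)C(C)(C)C)CC)(C(C)=C)[C@H](CNC(=O)OC(C)(C)C)CCOCc1ccc(OC)cc1
F6 | step 15 | 2-(chloromethyl)allyl compound (as F5 with CH2Cl in place of the allylic methyl) | CC(C)(C)[Si](C)(C)OC[C@](CC[C@@H](O[Si](C)(C)C(C)(C)C)CC)(C(=C)CCl)[C@H](CNC(=O)OC(C)(C)C)CCOCc1ccc(OC)cc1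
F7 | step 22 | epimer of 33 at the ester-bearing ring D carbon | CC[C@H](O[Si](C)(C)C(C)(C)C)CC[C@]1(CO[Si](C)(C)C(C)(C)C)[C@H]2CCC3=C4[C@@H](CC3)[C@H](C(=O)OC)C[C@]41CN(C(=O)OC(C)(C)C)C2
F8 | step 22 | N-Boc diol ester (33 without the two silyl groups) | CC[C@H](O)CC[C@]1(CO)[C@H]2CCC3=C4[C@@H](CC3)[C@@H](C(=O)OC)C[C@]41CN(C(=O)OC(C)(C)C)C2
F9 | step 22 | N-Boc diol ester, epimer at the ester-bearing ring D carbon (F7 without the two silyl groups) | CC[C@H](O)CC[C@]1(CO)[C@H]2CCC3=C4[C@@H](CC3)[C@H](C(=O)OC)C[C@]41CN(C(=O)OC(C)(C)C)C2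
F10 | step 22 | N-Boc bridged seven-membered lactone between the ring D carboxyl and the hydroxymethyl oxygen | CC[C@H](O)CC[C@]1(CO5)[C@H]2CCC3=C4[C@@H](CC3)[C@@H](C5=O)C[C@]41CN(C(=O)OC(C)(C)C)C2
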